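Late in both earlier runs, at 3.00 h, monomer in chains stands at 54.8% of the charge in cedar and 55.4% in maple, although maple was charged with 0.44 M of free monomer against 0.28 M in cedar. So at this pre-initiator charge the free monomer behaves as pseudo-first-order, and we carry the mean, 55.1%, to our flask, which has the same pre-initiator charge.

common to all: pre-initiator 20 mM
- cedar: free monomer 0.28 M; run made earlier
- maple: free monomer 0.44 M; run made earlier
- flask: free monomer 0.20 M; time 3.0 h

| run | time / h | monomer in chains / % | free monomer / % |
|---|---|---|---|
| cedar | 0.250 | 1.3 | 98.8 |
| cedar | 0.417 | 3.0 | 96.7 |
| cedar | 0.833 | 10.4 | 89.1 |
| cedar | 1.50 | 25.8 | 74.5 |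
| cedar | 3.00 | 54.8 | 43.5 |
| maple | 0.250 | 0.7 | 98.9 |
| maple | 0.417 | 3.2 | 96.7 |
| maple | 0.833 | 10.5 | 89.2 |
| maple | 1.50 | 25.4 | 74.0 |
| maple | 3.00 | 55.4 | 43.9 |

(scatter of a reading: 0.3 percentage points)

- the average divides the monomer in chains by the number of chains begun, living and dead together
- the analysis behind the earlier runs scatters by 0.3 percentage points, standard deviation
- the earlier runs do not show the number of chains; that part of a forecast is a guess

- whether the average number of monomer units in a chain (chains begun, living or dead) reaches 20 by 3.0 h (no / yes)
- average number of monomer units in a chain (chains begun, living or dead) at 3.0 h

The average length is monomer in chains divided by chains begun, so it needs a count of chains, which the runs do not show. As a first answer we suppose that each charged pre-initiator begins one chain, and this gives what we call the floor length, the conversion times the charge of free monomer over the charge of pre-initiator, 5.51 for our flask. Reaching 20 would ask that the chains begun be a share of 0.275 of the charged pre-initiator. We then go round once more. The last readings fall short of a closed balance, and as a share of the pre-initiator charge the shortfall averages 0.196, a rough reading under a scatter of 0.3 percentage points. If we guess that each missing unit marks a pre-initiator that began no chain, our length is 6.85, so our answer is no.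

The forecast also says no, but its length of 5.8 is lower than ours, with chains counted “assuming one chain per activated initiator, which is a guess”.

The flask gives no and a length of 8.97.

    free monomer + initiator → living end + monomer in chains (k = 0.520 M⁻¹ min⁻¹)
    free monomer + living end → monomer in chains + living end, rate k2*[living end]*[free monomer] (k = 0.501 M⁻¹ min⁻¹)
    initiator + monomer in chains → spent initiator (k = 1.22 M⁻¹ min⁻¹)
    pre-initiator → initiator (k = 0.0113 min⁻¹)

In this scheme each chain begun is a living end, so the flask's 0.0120 M of living end at 3.00 h is a share of 0.599 of the charged pre-initiator, which is less than the 0.804 of our second round. The neighbouring flask changes one setting, 0.34 M of free monomer with the pre-initiator charge as before, so its floor is 9.37. Divided by the same share, that floor gives 15.6, and the neighbouring flask gives 15.3, with 43.4% of its free monomer left at 3.00 h.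

The data were generated by integration with constants of no real substance; the scatter is artificial.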